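**Strategy.** Everything rests on opening the pyran ring (ring B) of the 2H-chromene across C3–C4 and O1–C2. One amine-catalysed domino joins salicylaldehyde 15 and enal 11: the γ-methyl of the enal becomes C3 and adds to the formyl carbon (C4) as a dienamine, then the phenol oxygen O1 closes on the β-carbon (C2) of the resulting iminium ion, whose face the catalyst selects. The step exploits C2 being a β-carbon once its methyl is written as CH2CHO, a carbon lost later by decarbonylation. The precursor enal carries the cyclohexane (ring C) stereocentres, set on (R)-carvone whose isopropenyl anchor is then excised. The hydroquinone (ring A) is unmasked last.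

Key step: step 10

Remark on the chemistry: the target is read as the (2S)-chromene with a (1R,3R)-cyclohexane; enal 11 is carried as its E/Z mixture and lactol 17 as its anomer mixture, because both converge in the following step.

Step 1
Reactants: 1 (R)-carvone
Product: 2 (5R,6S)-2,6-dimethyl-5-(prop-1-en-2-yl)cyclohex-2-en-1-one (major trans epimer)
Conditions: LiN(i-Pr)2, THF, −78 °C; MeI, −78 to −20 °C
Reagents that add atoms: iodomethane, CI
Why: Kinetic deprotonation of the cross-conjugated enone at C6 and enolate methylation, mainly trans to the C5 isopropenyl group, the C6 configuration being irrelevant because this centre is re-enolised in step 2.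

Step 2
Reactants: 2 (5R,6S)-2,6-dimethyl-5-(prop-1-en-2-yl)cyclohex-2-en-1-one; 3 2-(2-bromoethyl)-2-methyl-1,3-dioxolane
Product: 4 (5S,6S)-2,6-dimethyl-6-[2-(2-methyl-1,3-dioxolan-2-yl)ethyl]-5-(prop-1-en-2-yl)cyclohex-2-en-1-one
Conditions: LiN(i-Pr)2, THF/DMPU, −78 °C; 3, n-Bu4NI (cat.), −78 to 0 °C
Reagents that add atoms: none
Why: Enolate alkylation of the tetrasubstituted C6 enolate, in which the neighbouring isopropenyl group is pushed pseudoaxial by allylic strain and blocks its own face, so the side chain should enter trans to isopropenyl and set the quaternary centre.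

Step 3
Reactants: 4 (5S,6S)-2,6-dimethyl-6-[2-(2-methyl-1,3-dioxolan-2-yl)ethyl]-5-(prop-1-en-2-yl)cyclohex-2-en-1-one
Product: 5 (2S,3S,6R)-2,6-dimethyl-2-[2-(2-methyl-1,3-dioxolan-2-yl)ethyl]-3-(prop-1-en-2-yl)cyclohexan-1-one
Conditions: LiBH(s-Bu)3, THF, −78 °C; MeOH; then NaOMe (cat.), MeOH, 23 °C
Reagents that add atoms: none
Why: Conjugate hydride reduction of the α-methyl enone followed by base equilibration of the new CH(CH3) centre, which should settle with its methyl equatorial and trans to the axial quaternary methyl because the equatorial isopropenyl group locks the chair and the other epimer suffers a syn-diaxial methyl/methyl contact.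

Step 4
Reactants: 5 (2S,3S,6R)-2,6-dimethyl-2-[2-(2-methyl-1,3-dioxolan-2-yl)ethyl]-3-(prop-1-en-2-yl)cyclohexan-1-one
Product: 7 (2R,6R)-2,6-dimethyl-2-[2-(2-methyl-1,3-dioxolan-2-yl)ethyl]cyclohexan-1-one, via methoxy hydroperoxide 6 (not isolated)
Conditions: O3, MeOH, −78 °C; then FeSO4·7H2O, PhSH, −78 to 23 °C
Reagents that add atoms: none
Why: Hydrodealkenylation, in which Criegee ozonolysis in methanol gives the α-methoxy hydroperoxide, divalent iron cleaves the O–O bond, β-scission of the alkoxy radical expels methyl acetate and the secondary ring radical is quenched by fast hydrogen transfer from the thiol, so the anchor is removed by C–C cleavage while both stereocentres are kept.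

Step 5
Reactants: 7 (2R,6R)-2,6-dimethyl-2-[2-(2-methyl-1,3-dioxolan-2-yl)ethyl]cyclohexan-1-one
Product: 8 2-{2-[(1R,3R)-1,3-dimethyl-2-methylidenecyclohexyl]ethyl}-2-methyl-1,3-dioxolane
Conditions: Cp2TiMe2, toluene/THF, 70 °C, dark
Reagents that add atoms: dimethyltitanocene, [CH3-].[CH3-].[Ti+4].c1cc[cH-]c1.c1cc[cH-]c1
Why: Petasis methylenation through Cp2Ti=CH2 and an oxatitanacyclobutane, chosen because it is not basic, so the hindered ketone should be methylenated without epimerising the adjacent CH(CH3) centre or opening the ketal.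

Step 6
Reactants: 8 2-{2-[(1R,3R)-1,3-dimethyl-2-methylidenecyclohexyl]ethyl}-2-methyl-1,3-dioxolane
Product: 9 4-[(1R,3R)-1,3-dimethyl-2-methylidenecyclohexyl]butan-2-one
Conditions: PPTS, acetone/H2O, 50 °C
Reagents that add atoms: water, O
Why: Mild acid-catalysed ketal hydrolysis, under which the hindered exocyclic alkene should not migrate.

Step 7
Reactants: 9 4-[(1R,3R)-1,3-dimethyl-2-methylidenecyclohexyl]butan-2-one
Product: 11 (2E)-5-[(1R,3R)-1,3-dimethyl-2-methylidenecyclohexyl]-3-methylpent-2-enal, via unsaturated N-tert-butylimine 10 (not isolated)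
Conditions: N-tert-butyl-2-(trimethylsilyl)ethanimine, LiN(i-Pr)2, THF, −78 °C; 9, −78 to −20 °C; then aq. oxalic acid, 23 °C
Reagents that add atoms: N-tert-butyl-2-(trimethylsilyl)ethanimine, CC(C)(C)N=CC[Si](C)(C)C; water, O
Why: Peterson olefination of the unhindered methyl ketone with the lithiated silyl imine followed by imine hydrolysis gives the β-methyl enal in one operation, and its E/Z ratio does not matter because both isomers give the same dienamine in step 10.

Step 8
Reactants: 12 2,4,5-trimethoxybenzaldehyde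
Product: 14 2,4,5-trimethoxyphenol, via aryl formate 13 (not isolated)
Conditions: mCPBA, CH2Cl2, 0 to 23 °C; then K2CO3 (cat.), MeOH
Reagents that add atoms: 3-chloroperoxybenzoic acid, OOC(=O)c1cccc(Cl)c1
Why: Dakin-type Baeyer–Villiger oxidation, in which the electron-rich aryl group migrates to oxygen and the formate is removed by methanolysis.

Step 9
Reactants: 14 2,4,5-trimethoxyphenol
Product: 15 2-hydroxy-3,5,6-trimethoxybenzaldehyde
Conditions: MgCl2, Et3N, (CH2O)n, MeCN, reflux
Reagents that add atoms: paraformaldehyde (as formaldehyde), C=O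
Why: Magnesium-phenoxide-directed ortho-formylation (Casiraghi–Skattebøl type), which can only occur at the single free position ortho to the hydroxyl group.

Step 10
Reactants: 11 (2E)-5-[(1R,3R)-1,3-dimethyl-2-methylidenecyclohexyl]-3-methylpent-2-enal; 15 2-hydroxy-3,5,6-trimethoxybenzaldehyde
Product: 17 bridged lactol of (2S,4S)-2-{2-[(1R,3R)-1,3-dimethyl-2-methylidenecyclohexyl]ethyl}-5,6,8-trimethoxychroman in which the C2–CH2 arm and the C4 oxygen are joined through a CH(OH) carbon (anomer mixture), via hydroxy aldehyde 16 (not isolated)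
Conditions: (S)-2-{bis[3,5-bis(trifluoromethyl)phenyl](trimethylsilyloxy)methyl}pyrrolidine (30 mol %), toluene, 23 °C, 72 h
Reagents that add atoms: none
Why: The amine condenses with 11 to an iminium ion that loses a γ-methyl proton to give the cross-conjugated dienamine (so E and Z enal converge), whose terminal CH2 adds to the formyl carbon of 15 (vinylogous aldol, C3–C4) and regenerates an s-trans iminium ion whose β-carbon is then attacked by the ortho phenol oxygen (oxa-Michael, O1–C2), after which hydrolysis and lactol formation release the catalyst. The closest known reaction type is the diarylprolinol-silyl-ether-catalysed domino aldol/oxa-Michael reaction of electron-rich salicylaldehydes with β-methyl enals, which gives 2-alkyl-2-(2-oxoethyl)chroman-4-ol lactols. The chroman ring closes 6-exo-trig (oxygen onto the iminium β-carbon) and the lactol ring closes 6-exo-trig by hemiacetalisation of the C4 hydroxyl with the released aldehyde. C2 is set by the catalyst: by analogy with the known reaction, the (S)-pyrrolidine should give 2S; C4 is relayed from C2 because only the isomer with the C4 oxygen cis to the C2 arm can lactolise and the reversible aldol step feeds material into it (C4 is erased in step 13), and the anomeric carbon stays a mixture. The step needs the dienamine to react at the γ-methyl and not at the γ-methylene or the α-carbon, which the lower hindrance of the terminal CH2 and the cyclisation open only to this adduct should secure, and it needs a single phenol to cyclise, which 15 secures by having only one free hydroxyl ortho to the formyl group.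

Step 11
Reactants: 17 bridged lactol (anomer mixture)
Product: 18 (2S,4S)-2-{2-[(1R,3R)-1,3-dimethyl-2-methylidenecyclohexyl]ethyl}-5,6,8-trimethoxy-2-methyl-3,4-dihydro-2H-chromen-4-ol
Conditions: RhCl(PPh3)3 (1.1 equiv), toluene, 110 °C, Ar
Reagents that add atoms: none
Why: Tsuji–Wilkinson decarbonylation through the ring-opened hydroxy aldehyde 16 (insertion of monovalent rhodium into the formyl C–H bond, CO extrusion, reductive elimination), which turns the CH2CHO arm into the C2 methyl group without touching the C2 stereocentre.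

Step 12
Reactants: 18 (2S,4S)-2-{2-[(1R,3R)-1,3-dimethyl-2-methylidenecyclohexyl]ethyl}-5,6,8-trimethoxy-2-methyl-3,4-dihydro-2H-chromen-4-ol
Product: 19 (2S,4S)-2-{2-[(1R,3R)-1,3-dimethyl-2-methylidenecyclohexyl]ethyl}-4-hydroxy-6-methoxy-2-methyl-3,4-dihydro-2H-chromene-5,8-dione
Conditions: (NH4)2Ce(NO3)6, MeCN/H2O, 0 °C
Reagents that add atoms: water, O
Why: Oxidative demethylation by tetravalent cerium of the para-related C5 and C8 methoxy groups (arene radical cation, ipso attack of water, loss of methanol) should give the para-quinone with the C6 methoxy retained, and it is run before the C3=C4 bond exists so that no 2H-pyranoquinone able to open electrocyclically at C2 is formed.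

Step 13
Reactants: 19 (2S,4S)-2-{2-[(1R,3R)-1,3-dimethyl-2-methylidenecyclohexyl]ethyl}-4-hydroxy-6-methoxy-2-methyl-3,4-dihydro-2H-chromene-5,8-dione
Product: 21 (2S)-2-{2-[(1R,3R)-1,3-dimethyl-2-methylidenecyclohexyl]ethyl}-6-methoxy-2-methyl-2H-chromene-5,8-diol, via hydroquinone chromanol 20 (not isolated)
Conditions: Na2S2O4, EtOAc/H2O, 23 °C; organic phase dried, then PPTS (cat.), toluene, 45 °C, Ar, dark
Reagents that add atoms: none
Why: Dithionite reduction gives the hydroquinone, whose benzylic C4 hydroxyl, ortho to the C5 phenol, ionises under mild acid and loses H3 (E1 dehydration through an ortho-quinone methide or benzylic cation) to form the C3=C4 bond, a path that never breaks the O1–C2 bond and so should leave C2 as S.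

Compound list
1 | (R)-carvone, (5R)-2-methyl-5-(prop-1-en-2-yl)cyclohex-2-en-1-one | O=C1C(C)=CC[C@@H](C(C)=C)C1 | starting material
2 | (5R,6S)-2,6-dimethyl-5-(prop-1-en-2-yl)cyclohex-2-en-1-one (major epimer) | O=C1C(C)=CC[C@@H](C(C)=C)[C@@H]1C | intermediate
3 | 2-(2-bromoethyl)-2-methyl-1,3-dioxolane | CC1(CCBr)OCCO1 | starting material
4 | (5S,6S)-2,6-dimethyl-6-[2-(2-methyl-1,3-dioxolan-2-yl)ethyl]-5-(prop-1-en-2-yl)cyclohex-2-en-1-one | O=C1C(C)=CC[C@@H](C(C)=C)[C@]1(C)CCC1(C)OCCO1 | intermediate
5 | (2S,3S,6R)-2,6-dimethyl-2-[2-(2-methyl-1,3-dioxolan-2-yl)ethyl]-3-(prop-1-en-2-yl)cyclohexan-1-one | O=C1[C@H](C)CC[C@@H](C(C)=C)[C@]1(C)CCC1(C)OCCO1 | intermediate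
6 | methoxy hydroperoxide of 5 (1-hydroperoxy-1-methoxyethyl in place of isopropenyl, ring centres as in 5) | O=C1[C@H](C)CC[C@@H](C(C)(OC)OO)[C@]1(C)CCC1(C)OCCO1 | intermediate
7 | (2R,6R)-2,6-dimethyl-2-[2-(2-methyl-1,3-dioxolan-2-yl)ethyl]cyclohexan-1-one | O=C1[C@H](C)CCC[C@]1(C)CCC1(C)OCCO1 | intermediate
8 | 2-{2-[(1R,3R)-1,3-dimethyl-2-methylidenecyclohexyl]ethyl}-2-methyl-1,3-dioxolane | C=C1[C@H](C)CCC[C@]1(C)CCC1(C)OCCO1 | intermediate
9 | 4-[(1R,3R)-1,3-dimethyl-2-methylidenecyclohexyl]butan-2-one | C=C1[C@H](C)CCC[C@]1(C)CCC(C)=O | intermediate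
10 | N-tert-butyl-5-[(1R,3R)-1,3-dimethyl-2-methylidenecyclohexyl]-3-methylpent-2-en-1-imine | C=C1[C@H](C)CCC[C@]1(C)CCC(C)=CC=NC(C)(C)C | intermediate
11 | (2E)-5-[(1R,3R)-1,3-dimethyl-2-methylidenecyclohexyl]-3-methylpent-2-enal (Z isomer carried along) | C=C1[C@H](C)CCC[C@]1(C)CC/C(C)=C/C=O | intermediate
12 | 2,4,5-trimethoxybenzaldehyde | O=Cc1cc(OC)c(OC)cc1OC | starting material
13 | 2,4,5-trimethoxyphenyl formate | O=COc1cc(OC)c(OC)cc1OC | intermediate
14 | 2,4,5-trimethoxyphenol | Oc1cc(OC)c(OC)cc1OC | intermediate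
15 | 2-hydroxy-3,5,6-trimethoxybenzaldehyde | O=Cc1c(O)c(OC)cc(OC)c1OC | intermediate
16 | 2-[(2S,4S)-2-{2-[(1R,3R)-1,3-dimethyl-2-methylidenecyclohexyl]ethyl}-4-hydroxy-5,6,8-trimethoxy-3,4-dihydro-2H-chromen-2-yl]acetaldehyde | C=C1[C@H](C)CCC[C@]1(C)CC[C@@]1(CC=O)C[C@H](O)c2c(OC)c(OC)cc(OC)c2O1 | intermediate
17 | bridged lactol (ring-closed hemiacetal of 16, chroman centres 2S,4S, anomer mixture) | C=C1[C@H](C)CCC[C@]1(C)CC[C@@]12CC(O)O[C@@H](C1)c1c(OC)c(OC)cc(OC)c1O2 | intermediate
18 | (2S,4S)-2-{2-[(1R,3R)-1,3-dimethyl-2-methylidenecyclohexyl]ethyl}-5,6,8-trimethoxy-2-methyl-3,4-dihydro-2H-chromen-4-ol | C=C1[C@H](C)CCC[C@]1(C)CC[C@@]1(C)C[C@H](O)c2c(OC)c(OC)cc(OC)c2O1 | intermediate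
19 | (2S,4S)-2-{2-[(1R,3R)-1,3-dimethyl-2-methylidenecyclohexyl]ethyl}-4-hydroxy-6-methoxy-2-methyl-3,4-dihydro-2H-chromene-5,8-dione | C=C1[C@H](C)CCC[C@]1(C)CC[C@@]1(C)C[C@H](O)C2=C(O1)C(=O)C=C(OC)C2=O | intermediate
20 | (2S,4S)-2-{2-[(1R,3R)-1,3-dimethyl-2-methylidenecyclohexyl]ethyl}-6-methoxy-2-methyl-3,4-dihydro-2H-chromene-4,5,8-triol | C=C1[C@H](C)CCC[C@]1(C)CC[C@@]1(C)C[C@H](O)c2c(O)c(OC)cc(O)c2O1 | intermediate
21 | (2S)-2-{2-[(1R,3R)-1,3-dimethyl-2-methylidenecyclohexyl]ethyl}-6-methoxy-2-methyl-2H-chromene-5,8-diol | C=C1[C@H](C)CCC[C@]1(C)CC[C@@]1(C)C=Cc2c(O)c(OC)cc(O)c2O1 | target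

Total step count: 13. Longest linear sequence: 11 steps (steps 1 to 7, then 10 to 13).

Steps most likely to fail

Step 10. The hindered, electron-rich aldehyde 15 may be attacked too slowly, so that self-condensation of the enal or reaction of the dienamine at its α-carbon takes over. The catalyst may also discriminate poorly between the two alkyl groups on the β-carbon; if the sense of induction proved opposite to the precedent, the enantiomeric catalyst would be used. Fallback, setting out from ketone 9 and aldehyde 15 and coming back at 21: vinylmagnesium bromide adds to 9 to give the tertiary allylic alcohol F1 (both carbinol epimers), which n-BuLi and ClCO2Me convert into the methyl carbonate F2. Ph3P=CH2 converts 15 into the vinylphenol F3. Asymmetric allylic etherification with Pd2(dba)3·CHCl3 and the chiral trans-1,2-diaminocyclohexane bis(2-diphenylphosphinobenzamide) ligand (zerovalent palladium, rapidly equilibrating allyl complex, ligand enantiomer chosen for the S ether) joins F2 and F3 at the tertiary carbon to give the aryl ether F4 (O1–C2). Ring-closing metathesis with the second-generation Grubbs catalyst, RuCl2(=CHPh)(PCy3)(H2IMes), then closes C3=C4 to give the trimethoxychromene F5. (NH4)2Ce(NO3)6 at 0 °C gives the chromene quinone F6, which is reduced at once with Na2S2O4 to 21.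

Step 2. Elimination of HBr from the primary bromide 3 and O-alkylation may outrun C-alkylation at the hindered, fully substituted enolate carbon. Fallback, setting out from 2 and coming back at 4: the lithium enolate of 2 adds to (2-methyl-1,3-dioxolan-2-yl)acetaldehyde, again anti to the isopropenyl group, to give the β-hydroxy ketone F7. Phenyl chlorothionoformate and pyridine give the O-phenyl thionocarbonate F8. Barton–McCombie deoxygenation with Bu3SnH and AIBN removes the oxygen to give 4.

Step 11. Too little of the open form 16 may be present for rhodium to insert into the formyl C–H bond, and prolonged heating may reverse the oxa-Michael step from 16. Fallback, setting out from 17 and coming back at 18: PhI(OAc)2 and I2 under visible light turn the lactol hydroxyl into an alkoxy radical whose β-scission (Suárez fragmentation) cuts the CH(OH)–CH2 bond and gives the iodomethyl formate F9. Bu3SnH and AIBN reduce the iodide to the formate F10. K2CO3 in MeOH removes the formyl group to give 18.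

Further compounds
F1 | step 10 | 5-[(1R,3R)-1,3-dimethyl-2-methylidenecyclohexyl]-3-methylpent-1-en-3-ol (carbinol epimers) | C=C1[C@H](C)CCC[C@]1(C)CCC(C)(O)C=C
F2 | step 10 | methyl carbonate of F1 | C=C1[C@H](C)CCC[C@]1(C)CCC(C)(OC(=O)OC)C=C
F3 | step 10 | 2-ethenyl-3,4,6-trimethoxyphenol | C=Cc1c(O)c(OC)cc(OC)c1OC
F4 | step 10 | (S)-tertiary aryl ether, 2-ethenyl-3,4,6-trimethoxyphenyl ether of (3S)-5-[(1R,3R)-1,3-dimethyl-2-methylidenecyclohexyl]-3-methylpent-1-en-3-ol | C=C1[C@H](C)CCC[C@]1(C)CC[C@@](C)(C=C)Oc1c(C=C)c(OC)c(OC)cc1OC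
F5 | step 10 | (2S)-2-{2-[(1R,3R)-1,3-dimethyl-2-methylidenecyclohexyl]ethyl}-5,6,8-trimethoxy-2-methyl-2H-chromene | C=C1[C@H](C)CCC[C@]1(C)CC[C@@]1(C)C=Cc2c(OC)c(OC)cc(OC)c2O1
F6 | step 10 | (2S)-2-{2-[(1R,3R)-1,3-dimethyl-2-methylidenecyclohexyl]ethyl}-6-methoxy-2-methyl-2H-chromene-5,8-dione | C=C1[C@H](C)CCC[C@]1(C)CC[C@@]1(C)C=CC2=C(O1)C(=O)C=C(OC)C2=O
F7 | step 2 | aldol adduct, 6-[1-hydroxy-2-(2-methyl-1,3-dioxolan-2-yl)ethyl] analogue of 4 (carbinol epimers) | O=C1C(C)=CC[C@@H](C(C)=C)[C@]1(C)C(O)CC1(C)OCCO1
F8 | step 2 | O-phenyl thionocarbonate of F7 | O=C1C(C)=CC[C@@H](C(C)=C)[C@]1(C)C(OC(=S)Oc1ccccc1)CC1(C)OCCO1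
F9 | step 11 | 4-formyloxy-2-(iodomethyl) analogue of 18 | C=C1[C@H](C)CCC[C@]1(C)CC[C@@]1(CI)C[C@H](OC=O)c2c(OC)c(OC)cc(OC)c2O1
F10 | step 11 | 4-O-formate of 18 | C=C1[C@H](C)CCC[C@]1(C)CC[C@@]1(C)C[C@H](OC=O)c2c(OC)c(OC)cc(OC)c2O1
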